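The runs were generated by integration from invented constants, and the scatter is random.

- Read each c(target) as starting material turned: the overall equation takes one starting material and one reagent for every target.

| setting | south-east | west | east | south |
|---|---|---|---|---|
| starting material | 0.0800 M | 0.0800 M | 0.120 M | 0.0160 M |
| reagent | 0.240 M | 0.720 M | 0.240 M | 0.0480 M |
| free catalyst | 0.00400 M | 0.00400 M | 0.00400 M | 0.00400 M |
| time |  |  |  | 4.9 min |

- south-east run (time / min: [target] / M): 0.61: 0.0093; 1.2: 0.0168; 1.8: 0.0247; 2.5: 0.0309; 3.1: 0.0347; 3.7: 0.0403; 4.3: 0.0424; 4.9: 0.0463
- west run (time / min: [target] / M): 0.61: 0.0265; 1.2: 0.0444; 1.8: 0.0570; 2.5: 0.0663; 3.1: 0.0718; 3.7: 0.0746; 4.3: 0.0768; 4.9: 0.0775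
- east run (time / min: [target] / M): 0.61: 0.0127; 1.2: 0.0225; 1.8: 0.0317; 2.5: 0.0400; 3.1: 0.0460; 3.7: 0.0517; 4.3: 0.0555; 4.9: 0.0613

(readings scatter by 6 × 10⁻⁴ M)

- Overall: starting material + reagent -> target, with free catalyst as catalyst.
- Constant volume, constant temperature.
- The analysis sees a species whether free or bound.
- An order is taken over about fifteen percent of the charge, up and down.

1. how the opening rate goes with [starting material] round the charge of the south-east run: the exponent of the rate at two percent of starting material gone to target (one fixed amount of target, the same in the runs compared)
2. how the opening rate goes with [reagent] round the charge of the south-east run: the exponent of the rate at two percent of starting material gone to target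
3. target in the south run at 4.9 min, as a share of the starting material charged

- Follow one molecule of starting material: its chance of turning per minute is k·c(reagent), where k is the turning constant (apparent second-order rate constant).
- Integrate that chance up to the last south-east reading, with c(reagent) and c(starting material) each taken as a share of its charge. The logarithm of the first share over the second, divided by the difference of the charges and by the time, gives k = 0.829 L mol⁻¹ min⁻¹.
- Carry this k unchanged to the south run, which has the same charge ratio but is diluted 5.00-fold, and 17.2 % of its starting material has turned by 4.9 min.
- That unchanged k is the weak link, so test it. At 0.61 min, the east run holds 1.37 times the target of the south-east run, on 1.50 times the starting material.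
- Define the dilution exponent m as one minus the order read from that pair at one fixed time; k then goes as the charge of starting material to the power −m. The readings give m = 0.232, with a scatter of 0.197, so the order in starting material at that fixed time reads 0.768.
- Reforge the link: k in the south run becomes 1.20 L mol⁻¹ min⁻¹, and the share turned becomes 23.8 %. Commit to that.
- The forecast gives 0.8 (0.62 to 0.95) for the order in starting material, 1.1 (0.95 to 1.3) for the order in reagent, and 20 % (16 % to 24.5 %) for the south run, on the ground that “more starting material slows the catalyst a little”. My share stands higher than its 20 %.
- The south run gives 23.2 %, and the orders come out at 0.67 in starting material and 1.0 in reagent.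

    2 free catalyst ⇌ catalyst dimer, settled at all times (194.0 L mol⁻¹)
    free catalyst + starting material + reagent → target + free catalyst (870.0 L² mol⁻² min⁻¹)
    2 free catalyst → 2 spent catalyst (55.56 L mol⁻¹ min⁻¹)
    2 starting material ⇌ idle substrate dimer, settled at all times (15.10 L mol⁻¹)

- Turn the south result back through the integrated form: it asks for k = 1.17 L mol⁻¹ min⁻¹, which is 1.41 times the south-east value and means a dilution exponent of 0.213. Now take the east run: m puts its k at 0.755 L mol⁻¹ min⁻¹, smaller than the south-east value. That puts target at a quarter of the starting material charged at 1.70 min, and the east run reaches it at 1.71 min.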